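Ring A of the target (C-1 CH2 bridge, C-2 OH, C-3 prenyl, C-4 OH, C-5 isobutyryl, C-6 OMe) has its prenyl carbon between two hydroxyls and para to the methoxy group, the pattern of a methylated triketide. The route therefore disconnects the ring A bond between C-2 and C-3: a 4-methoxy-2-pyrone bearing a 6-(4-methylpent-3-enyl) chain is opened by methoxide and its side-chain CH2 folds onto the former lactone carbonyl, giving ring A in one operation with the methyl ether already distinguished from both phenols. Acylation at C-5 and a methylene link from C-1 to the pyrone made from 3-pentanone complete the target.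

Key step: step 2

Remark: the target has no stereocentre; silyl enol ether 13 is carried as an E/Z mixture because both isomers converge on pyrone 16, and acid chloride 15 is racemic at a centre that is lost on enolisation.

Step 1
Reactants: 1 4-methoxy-6-methyl-2H-pyran-2-one; 2 prenyl bromide
Product: 4 4-methoxy-6-(4-methylpent-3-en-1-yl)-2H-pyran-2-one, via lithiated pyrone 3 (not isolated)
Conditions: LiN(iPr)2, THF, −78 °C; then 2, DMPU, −78 → −30 °C
Reagents that add atoms: none
Why: Vinylogous enolate alkylation, in which LiN(iPr)2 removes a proton from the 6-methyl group to give the extended dienolate 3 and its terminal carbon displaces bromide from the primary allylic halide by SN2, restoring the pyrone without forming a stereocentre.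

Step 2
Reactants: 4 4-methoxy-6-(4-methylpent-3-en-1-yl)-2H-pyran-2-one
Product: 6 5-methoxy-2-(3-methylbut-2-en-1-yl)benzene-1,3-diol, via open-chain keto ester 5 (not isolated)
Conditions: NaOMe (5 equiv), dry degassed MeOH, sealed tube, 170 °C; then AcOH, 0 °C
Reagents that add atoms: none
Why: Methoxide adds to the lactone carbonyl of 4 and the ring opens to keto ester 5, in which the ester and the ketone arm remain cis on the enol-ether double bond (2E geometry) because both were ring members. Deprotonation of the side-chain CH2 next to the freed ketone gives an enolate whose carbon attacks the ester carbonyl, methoxide is expelled and the first-formed keto tautomer aromatises to the phenoxide of 6, which creates the bond between C-2 and C-3 of ring A; the ring closes in a 6-(enolendo)-exo-trig mode, a Claisen (Dieckmann-type) condensation. The closest known reactions are the base-induced isomerisation of 4-methoxy-6-methyl-2-pyrone to 5-methoxyresorcinol under forcing conditions and the Claisen folding of 3,5-dioxoalkanoates to phloroglucinols, the only change here being that the nucleophilic carbon is a CH2 instead of a CH3. No stereocentre is formed. The step needs site selectivity between the two α-carbons of the ketone: the more acidic ring-derived CH2 can only re-close to pyrone 4 (C–C closure from it would need a four-membered ring), so only the side-chain enolate is productive and irreversible aromatisation drains all equilibria towards 6. Because base and solvent match the enol methyl ether and the transient methyl ester, every exchange is degenerate and the methoxy group at C-6 of ring A emerges already distinguished from the hydroxyls at C-2 and C-4.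

Step 3
Reactants: 6 5-methoxy-2-(3-methylbut-2-en-1-yl)benzene-1,3-diol
Product: 7 5-methoxy-1,3-bis(methoxymethoxy)-2-(3-methylbut-2-en-1-yl)benzene
Conditions: MOMCl, iPr2NEt, CH2Cl2, 0 °C → rt
Reagents that add atoms: chloromethyl methyl ether (MOMCl), COCCl
Why: Williamson-type O-alkylation of both phenols by the hard α-chloro ether gives the symmetric bis-acetal, whose OMOM groups protect the phenols from base and direct the metalation of the next step.

Step 4
Reactants: 7 5-methoxy-1,3-bis(methoxymethoxy)-2-(3-methylbut-2-en-1-yl)benzene; 8 N-methoxy-N,2-dimethylpropanamide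
Product: 10 1-[6-methoxy-2,4-bis(methoxymethoxy)-3-(3-methylbut-2-en-1-yl)phenyl]-2-methylpropan-1-one, via aryllithium 9 (not isolated)
Conditions: n-BuLi, THF, 0 °C; then 8, −78 °C → rt; aq. NH4Cl
Reagents that add atoms: none
Why: Directed ortho-metalation followed by a Weinreb ketone synthesis, since the two equivalent ring C–H positions of 7 each lie between a coordinating OMOM and an OMe group and the chelated tetrahedral adduct of 9 with the N-methoxy amide releases the ketone only on work-up, so over-addition is excluded.

Step 5
Reactants: 10 1-[6-methoxy-2,4-bis(methoxymethoxy)-3-(3-methylbut-2-en-1-yl)phenyl]-2-methylpropan-1-one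
Product: 11 1-[2,4-dihydroxy-6-methoxy-3-(3-methylbut-2-en-1-yl)phenyl]-2-methylpropan-1-one
Conditions: HCl (3 M aq.), MeOH, rt
Reagents that add atoms: none
Why: Acid-catalysed acetal exchange with methanol removes both MOM groups at room temperature, conditions mild enough that the prenyl group next to the liberated phenols should not cyclise to a chroman.

Step 6
Reactants: 12 pentan-3-one
Product: 13 3-(trimethylsilyloxy)pent-2-ene
Conditions: TMSCl, Et3N, DMF, 80 °C
Reagents that add atoms: chlorotrimethylsilane (TMSCl), C[Si](C)(C)Cl
Why: Silyl enol ether formation under equilibrating amine conditions, free of regiochemical ambiguity because the ketone is symmetric.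

Step 7
Reactants: 13 3-(trimethylsilyloxy)pent-2-ene; 14 malonyl dichloride
Product: 16 6-ethyl-4-hydroxy-5-methyl-2H-pyran-2-one, via acid chloride 15 (not isolated)
Conditions: Et2O, −78 °C → rt
Reagents that add atoms: none
Why: Pyrone annulation of a silyl enol ether with malonyl dichloride, in which C-acylation by one acid chloride gives 15 and the enol oxygen of its ethyl ketone then lactonises onto the second acid chloride with loss of HCl.

Step 8
Reactants: 16 6-ethyl-4-hydroxy-5-methyl-2H-pyran-2-one; 17 N,N-dimethylmethyleneiminium iodide; 11 1-[2,4-dihydroxy-6-methoxy-3-(3-methylbut-2-en-1-yl)phenyl]-2-methylpropan-1-one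
Product: 20 3-{[2,4-dihydroxy-6-methoxy-3-(3-methylbut-2-en-1-yl)-5-(2-methylpropanoyl)phenyl]methyl}-6-ethyl-4-hydroxy-5-methyl-2H-pyran-2-one, via Mannich base 18 (not isolated), via methylene dione 19 (not isolated)
Conditions: 16, 17 (1.0 equiv), MeCN, rt; then 11, 70 °C
Reagents that add atoms: none
Why: Mannich reaction at the nucleophilic C-3 of the 4-hydroxypyrone, thermal E1cB loss of dimethylamine to the 3-methylene dione 19 and Michael-type C-alkylation (carba-Betti coupling) by C-1 of ring A, the only unsubstituted ring carbon of phenol 11, with the pyrone fully converted to 18 before 11 is added so that no free pyrone competes and no stereocentre arises.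

Compound list
1 | 4-methoxy-6-methyl-2H-pyran-2-one | COc1cc(C)oc(=O)c1 | starting material
2 | prenyl bromide (1-bromo-3-methylbut-2-ene) | CC(C)=CCBr | starting material
3 | [(4-methoxy-2-oxo-2H-pyran-6-yl)methyl]lithium (extended lithium dienolate of 1) | [Li]Cc1cc(OC)cc(=O)o1 | intermediate (not isolated)
4 | 4-methoxy-6-(4-methylpent-3-en-1-yl)-2H-pyran-2-one | COc1cc(CCC=C(C)C)oc(=O)c1 | intermediate
5 | methyl (2E)-3-methoxy-9-methyl-5-oxodeca-2,8-dienoate (present as its sodium enolate) | COC(=O)/C=C(/OC)CC(=O)CCC=C(C)C | intermediate (not isolated)
6 | 5-methoxy-2-(3-methylbut-2-en-1-yl)benzene-1,3-diol | COc1cc(O)c(CC=C(C)C)c(O)c1 | intermediate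
7 | 5-methoxy-1,3-bis(methoxymethoxy)-2-(3-methylbut-2-en-1-yl)benzene | COCOc1cc(OC)cc(OCOC)c1CC=C(C)C | intermediate
8 | N-methoxy-N,2-dimethylpropanamide | CC(C)C(=O)N(C)OC | starting material
9 | [6-methoxy-2,4-bis(methoxymethoxy)-3-(3-methylbut-2-en-1-yl)phenyl]lithium | COCOc1c([Li])c(OC)cc(OCOC)c1CC=C(C)C | intermediate (not isolated)
10 | 1-[6-methoxy-2,4-bis(methoxymethoxy)-3-(3-methylbut-2-en-1-yl)phenyl]-2-methylpropan-1-one | COCOc1c(C(=O)C(C)C)c(OC)cc(OCOC)c1CC=C(C)C | intermediate
11 | 1-[2,4-dihydroxy-6-methoxy-3-(3-methylbut-2-en-1-yl)phenyl]-2-methylpropan-1-one | COc1cc(O)c(CC=C(C)C)c(O)c1C(=O)C(C)C | intermediate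
12 | pentan-3-one | CCC(=O)CC | starting material
13 | 3-(trimethylsilyloxy)pent-2-ene (E/Z mixture) | CC=C(CC)O[Si](C)(C)C | intermediate
14 | malonyl dichloride | O=C(Cl)CC(=O)Cl | starting material
15 | 4-methyl-3,5-dioxoheptanoyl chloride (racemic) | CCC(=O)C(C)C(=O)CC(=O)Cl | intermediate (not isolated)
16 | 6-ethyl-4-hydroxy-5-methyl-2H-pyran-2-one | CCc1oc(=O)cc(O)c1C | intermediate
17 | N,N-dimethylmethyleneiminium iodide | C=[N+](C)C.[I-] | starting material
18 | 3-[(dimethylamino)methyl]-6-ethyl-4-hydroxy-5-methyl-2H-pyran-2-one (formed as its hydroiodide) | CCc1oc(=O)c(CN(C)C)c(O)c1C | intermediate (not isolated)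
19 | 6-ethyl-5-methyl-3-methylidene-2H-pyran-2,4(3H)-dione | CCC1=C(C)C(=O)C(=C)C(=O)O1 | intermediate (not isolated)
20 | 3-{[2,4-dihydroxy-6-methoxy-3-(3-methylbut-2-en-1-yl)-5-(2-methylpropanoyl)phenyl]methyl}-6-ethyl-4-hydroxy-5-methyl-2H-pyran-2-one | CCc1oc(=O)c(Cc2c(O)c(CC=C(C)C)c(O)c(C(=O)C(C)C)c2OC)c(O)c1C | target

Total step count: 8 steps.
Longest linear sequence: 6 steps (steps 1, 2, 3, 4, 5 and 8); steps 6 and 7 form the convergent pyrone arm.

Steps most likely to fail

1. Step 2. The ring opening may simply reverse, with the doubly activated ring-derived methylene acting as a resting enolate that returns the pyrone. Closure from the weakly acidic side-chain CH2 may then be too slow to compete with hydrolysis and decarboxylation by traces of water, with intermolecular condensation, or with base-induced migration of the prenyl double bond at the high temperature. The fallback builds the same substitution pattern by known aryl-metal chemistry and sets out from prenyl bromide 2. Commercial 5-methoxyresorcinol (COc1cc(O)cc(O)c1) is protected with MOMCl and iPr2NEt in CH2Cl2 to 1-methoxy-3,5-bis(methoxymethoxy)benzene F1. F1 is lithiated with n-BuLi in THF at 0 °C at the carbon between the two OMOM groups, the stronger pair of directing groups, to give [4-methoxy-2,6-bis(methoxymethoxy)phenyl]lithium F2. F2 is alkylated with 2 at −78 °C → rt, and any isomer from metalation between OMOM and OMe would be removed by chromatography. This returns to the route at compound 7 and replaces steps 1 to 3.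

2. Step 8. Incomplete aminomethylation would leave free pyrone that captures the methylene dione and diverts material into a symmetric methylene-bridged pyrone dimer. The heterodiene could also undergo cycloaddition with the prenyl alkene, and C-alkylation at the hindered C-1 of ring A, between OH and OMe, may be slow. The fallback inverts the roles of the partners and sets out from compound 11. Aminomethylation of 11 at its unsubstituted ring carbon with 17 (CH2Cl2, rt; NaHCO3 work-up) should give the phenolic Mannich base 1-[3-[(dimethylamino)methyl]-4,6-dihydroxy-2-methoxy-5-(3-methylbut-2-en-1-yl)phenyl]-2-methylpropan-1-one F3. Heating F3 with pyrone 16 in dioxane at 100 °C expels dimethylamine to the ortho-quinone methide 3-hydroxy-5-methoxy-6-methylidene-2-(3-methylbut-2-en-1-yl)-4-(2-methylpropanoyl)cyclohexa-2,4-dien-1-one F4. C-3 of 16 adds to F4 in a Michael reaction, which returns to the route at target 20.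

3. Step 4. Acyl transfer to an aryllithium flanked by two ortho substituents may be slow, so that deprotonation at the benzylic-allylic CH2 of the prenyl group or base-induced fragmentation of the N-methoxy amide competes. The fallback sets out from compound 7 and replaces acyl substitution by carbonyl addition and oxidation. Aryllithium 9, generated as before, is added to isobutyraldehyde (CC(C)C=O) in THF at −78 °C to give 1-[6-methoxy-2,4-bis(methoxymethoxy)-3-(3-methylbut-2-en-1-yl)phenyl]-2-methylpropan-1-ol F5 (racemic). F5 is oxidised with Dess–Martin periodinane (NaHCO3, CH2Cl2, rt), which returns to the route at compound 10 at the cost of one more step.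

Further compounds
F1 | step 2 | 1-methoxy-3,5-bis(methoxymethoxy)benzene | COCOc1cc(OC)cc(OCOC)c1
F2 | step 2 | [4-methoxy-2,6-bis(methoxymethoxy)phenyl]lithium | COCOc1cc(OC)cc(OCOC)c1[Li]
F3 | step 8 | 1-[3-[(dimethylamino)methyl]-4,6-dihydroxy-2-methoxy-5-(3-methylbut-2-en-1-yl)phenyl]-2-methylpropan-1-one | COc1c(CN(C)C)c(O)c(CC=C(C)C)c(O)c1C(=O)C(C)C
F4 | step 8 | 3-hydroxy-5-methoxy-6-methylidene-2-(3-methylbut-2-en-1-yl)-4-(2-methylpropanoyl)cyclohexa-2,4-dien-1-one | C=C1C(=O)C(CC=C(C)C)=C(O)C(C(=O)C(C)C)=C1OC
F5 | step 4 | 1-[6-methoxy-2,4-bis(methoxymethoxy)-3-(3-methylbut-2-en-1-yl)phenyl]-2-methylpropan-1-ol (racemic) | COCOc1c(C(O)C(C)C)c(OC)cc(OCOC)c1CC=C(C)C
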